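**Strategy.** The benzoate ring is cut at two neighbouring bonds at once: the diaryl ether bond at C6 and the bond from C1 to the carboxyl carbon. The feature used is that C1 of this ring is flanked by two oxygenated carbons, C2 (prenyloxy) and C6 (aryloxy), with the C4 methyl para to it. A 3-alkoxybenzyne delivers exactly this 1,2,3-array when an oxygen nucleophile enters at the carbon remote from the ether and CO2 is taken up next to it. One operation thus unites a phenoxide, an aryne and CO2. The aryne precursor is an ortho-silylaryl triflate carrying the prenyl ether beside silicon; the phenol partner holds the future CH2OH as a dioxolane.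

Key step: step 7

Assumption: the target is achiral and its only alkene carries two identical methyl groups, so no stereochemical element has to be set; the aryl prenyl ether is taken to tolerate brief n-BuLi/TMEDA at −78 °C and dilute aqueous HCl at room temperature.

**Route**

Step 1
Reactants: 1 orcinol (5-methylbenzene-1,3-diol); 2 prenyl bromide (1-bromo-3-methylbut-2-ene)
Product: 3 3-methyl-5-[(3-methylbut-2-en-1-yl)oxy]phenol
Conditions: K2CO3, acetone, reflux (1 in threefold excess)
Reagents that add atoms: none
Why: Williamson O-alkylation of a phenoxide by a primary allylic bromide; the excess of the diol should favour the mono-ether, and unreacted water-soluble orcinol is washed out.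

Step 2
Reactants: 3 3-methyl-5-[(3-methylbut-2-en-1-yl)oxy]phenol
Product: 4 3-methyl-5-[(3-methylbut-2-en-1-yl)oxy]phenyl N-isopropylcarbamate
Conditions: i-PrNCO, Et3N (cat.), CH2Cl2, rt
Reagents that add atoms: isopropyl isocyanate, CC(C)N=C=O
Why: Amine-catalysed addition of a phenol to an isocyanate (carbamoylation) should install a strong ortho-directing group that can later be removed under mild base.

Step 3
Reactants: 4 3-methyl-5-[(3-methylbut-2-en-1-yl)oxy]phenyl N-isopropylcarbamate
Product: 8 5-methyl-3-[(3-methylbut-2-en-1-yl)oxy]-2-(trimethylsilyl)phenyl N-isopropylcarbamate, via N-silyl carbamate 5 (not isolated), via aryllithium 6 (not isolated), via N-silyl C-silyl carbamate 7 (not isolated)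
Conditions: TBSOTf, TMEDA, Et2O, 0 °C to rt; n-BuLi (1.3 equiv), TMEDA, −78 °C, 30 min; TMSCl, −78 °C to rt; aq NaHSO4
Reagents that add atoms: chlorotrimethylsilane, C[Si](C)(C)Cl
Why: Directed ortho-metalation of an aryl O-carbamate with in situ N-silyl protection: the C–H between the carbamate oxygen and the ether oxygen is the most acidic and best-coordinated site, so lithiation and silyl quench should place TMS there, the N–Si bond being cleaved on acidic work-up.

Step 4
Reactants: 8 5-methyl-3-[(3-methylbut-2-en-1-yl)oxy]-2-(trimethylsilyl)phenyl N-isopropylcarbamate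
Product: 10 5-methyl-3-[(3-methylbut-2-en-1-yl)oxy]-2-(trimethylsilyl)phenyl trifluoromethanesulfonate, via silylphenol 9 (not isolated)
Conditions: Et2NH, DBU, MeCN, 40 °C; then PhNTf2, rt
Reagents that add atoms: N-phenylbis(trifluoromethanesulfonimide), O=S(=O)(N(c1ccccc1)S(=O)(=O)C(F)(F)F)C(F)(F)F
Why: E1cB cleavage of the secondary carbamate (isopropyl isocyanate expelled and scavenged by diethylamine) should free the phenoxide, which is triflated in the same pot, the established one-pot entry to ortho-silylaryl triflates that avoids handling the acid-sensitive silylphenol.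

Step 5
Reactants: 11 2,4-dimethoxyphenol
Product: 12 2-hydroxy-3,5-dimethoxybenzaldehyde
Conditions: MgCl2, Et3N, (CH2O)n, MeCN, reflux
Reagents that add atoms: paraformaldehyde (as formaldehyde), C=O
Why: Magnesium-mediated ortho-formylation of a phenol (Casnati–Skattebøl): the magnesium phenoxide delivers formaldehyde only ortho to oxygen, and C6 is the single free ortho carbon.

Step 6
Reactants: 12 2-hydroxy-3,5-dimethoxybenzaldehyde
Product: 13 2-(1,3-dioxolan-2-yl)-4,6-dimethoxyphenol
Conditions: HOCH2CH2OH, p-TsOH (cat.), toluene, Dean–Stark reflux; Et3N quench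
Reagents that add atoms: ethylene glycol, OCCO
Why: Acid-catalysed acetalisation with azeotropic removal of water should give the base-stable dioxolane, so that neither the aryne nor the aryl anion of step 7 meets a carbonyl group or an O–H other than the phenol.

Step 7
Reactants: 10 5-methyl-3-[(3-methylbut-2-en-1-yl)oxy]-2-(trimethylsilyl)phenyl trifluoromethanesulfonate; 13 2-(1,3-dioxolan-2-yl)-4,6-dimethoxyphenol; 14 carbon dioxide
Product: 19 2-[2-(1,3-dioxolan-2-yl)-4,6-dimethoxyphenoxy]-4-methyl-6-[(3-methylbut-2-en-1-yl)oxy]benzoic acid, via potassium phenoxide 15 (not isolated), via aryne 16 (not isolated), via aryl potassium adduct 17 (not isolated), via potassium carboxylate 18 (not isolated)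
Conditions: 13 (1.3 equiv), KH, THF, 0 °C; then 18-crown-6, KF, CO2 (1 atm), 10 added over 2 h, 0 °C to rt; aq NaHCO3 extraction, then cold 10% aq citric acid
Reagents that add atoms: none
Why: Proposed new method: fluoride attacks silicon of 10 and expels triflate to give 5-methyl-3-prenyloxybenzyne 16, the crown-activated phenoxide 15 adds through oxygen to the aryne carbon remote from the prenyloxy group, and the resulting aryl anion 17, sited between the two ether oxygens, is captured by CO2 to give carboxylate 18. The closest known reaction types are the three-component coupling of arynes with amines and CO2 to anthranilic acids and the fluoride-mediated O-arylation of phenols by ortho-silylaryl triflates; joining a phenoxide addition to a CO2 quench is the untested element. No ring is closed and no stereocentre is formed. The required regiochemistry (oxygen at C6, carboxyl at C1 of the benzoate) should follow from the distortion of a 3-alkoxyaryne, whose distal carbon is the electrophilic terminus and whose proximal carbon best carries negative charge next to the inductively withdrawing oxygen. O-arylation over C-arylation is secured because both ortho positions and the para position of phenoxide 15 are substituted. Carboxylation over protonation is favoured by a KH-derived phenoxide in THF that offers no O–H or N–H acid and by CO2 saturation, and bicarbonate extraction separates the acid from any neutral diaryl ether.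

Step 8
Reactants: 19 2-[2-(1,3-dioxolan-2-yl)-4,6-dimethoxyphenoxy]-4-methyl-6-[(3-methylbut-2-en-1-yl)oxy]benzoic acid
Product: 20 methyl 2-[2-(1,3-dioxolan-2-yl)-4,6-dimethoxyphenoxy]-4-methyl-6-[(3-methylbut-2-en-1-yl)oxy]benzoate
Conditions: MeI, K2CO3, DMF, rt (19 used directly after isolation)
Reagents that add atoms: iodomethane, CI
Why: SN2 alkylation of the carboxylate by iodomethane should esterify the di-ortho-substituted acid without attack at its hindered carbonyl carbon, and the basic medium keeps the acetal intact.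

Step 9
Reactants: 20 methyl 2-[2-(1,3-dioxolan-2-yl)-4,6-dimethoxyphenoxy]-4-methyl-6-[(3-methylbut-2-en-1-yl)oxy]benzoate
Product: 22 methyl 2-[2-(hydroxymethyl)-4,6-dimethoxyphenoxy]-4-methyl-6-[(3-methylbut-2-en-1-yl)oxy]benzoate, via aldehyde 21 (not isolated)
Conditions: 1 M aq HCl, THF, rt; then aq NaHCO3 to pH 8, NaBH4, MeOH, 0 °C
Reagents that add atoms: water, O
Why: Acid-catalysed acetal hydrolysis followed in the same flask by chemoselective sodium borohydride reduction of the aldehyde should give the benzylic alcohol, the hindered 2,6-disubstituted methyl ester and the prenyl ether being inert to both operations.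

**Compound list**

1 | orcinol (5-methylbenzene-1,3-diol) | Cc1cc(O)cc(O)c1 | starting material
2 | prenyl bromide (1-bromo-3-methylbut-2-ene) | CC(C)=CCBr | starting material
3 | 3-methyl-5-[(3-methylbut-2-en-1-yl)oxy]phenol | Cc1cc(O)cc(OCC=C(C)C)c1 | intermediate
4 | 3-methyl-5-[(3-methylbut-2-en-1-yl)oxy]phenyl N-isopropylcarbamate | Cc1cc(OCC=C(C)C)cc(OC(=O)NC(C)C)c1 | intermediate
5 | 3-methyl-5-[(3-methylbut-2-en-1-yl)oxy]phenyl N-(tert-butyldimethylsilyl)-N-isopropylcarbamate (in situ) | Cc1cc(OCC=C(C)C)cc(OC(=O)N(C(C)C)[Si](C)(C)C(C)(C)C)c1 | intermediate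
6 | 2-lithio derivative of 5 (in situ) | Cc1cc(OCC=C(C)C)c([Li])c(OC(=O)N(C(C)C)[Si](C)(C)C(C)(C)C)c1 | intermediate
7 | 5-methyl-3-[(3-methylbut-2-en-1-yl)oxy]-2-(trimethylsilyl)phenyl N-(tert-butyldimethylsilyl)-N-isopropylcarbamate (in situ) | Cc1cc(OCC=C(C)C)c([Si](C)(C)C)c(OC(=O)N(C(C)C)[Si](C)(C)C(C)(C)C)c1 | intermediate
8 | 5-methyl-3-[(3-methylbut-2-en-1-yl)oxy]-2-(trimethylsilyl)phenyl N-isopropylcarbamate | Cc1cc(OCC=C(C)C)c([Si](C)(C)C)c(OC(=O)NC(C)C)c1 | intermediate
9 | 5-methyl-3-[(3-methylbut-2-en-1-yl)oxy]-2-(trimethylsilyl)phenol (in situ, as its DBU-H+ phenoxide) | Cc1cc(OCC=C(C)C)c([Si](C)(C)C)c(O)c1 | intermediate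
10 | 5-methyl-3-[(3-methylbut-2-en-1-yl)oxy]-2-(trimethylsilyl)phenyl trifluoromethanesulfonate | Cc1cc(OCC=C(C)C)c([Si](C)(C)C)c(OS(=O)(=O)C(F)(F)F)c1 | intermediate
11 | 2,4-dimethoxyphenol | COc1ccc(O)c(OC)c1 | starting material
12 | 2-hydroxy-3,5-dimethoxybenzaldehyde | COc1cc(OC)c(O)c(C=O)c1 | intermediate
13 | 2-(1,3-dioxolan-2-yl)-4,6-dimethoxyphenol | COc1cc(OC)c(O)c(C2OCCO2)c1 | intermediate
14 | carbon dioxide | O=C=O | starting material
15 | potassium 2-(1,3-dioxolan-2-yl)-4,6-dimethoxyphenoxide (in situ) | COc1cc(OC)c([O-])c(C2OCCO2)c1.[K+] | intermediate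
16 | 5-methyl-3-[(3-methylbut-2-en-1-yl)oxy]benzyne (in situ) | CC1=CC#CC(OCC=C(C)C)=C1 | intermediate
17 | {2-[2-(1,3-dioxolan-2-yl)-4,6-dimethoxyphenoxy]-4-methyl-6-[(3-methylbut-2-en-1-yl)oxy]phenyl}potassium (in situ) | Cc1cc(OCC=C(C)C)c([K])c(Oc2c(C3OCCO3)cc(OC)cc2OC)c1 | intermediate
18 | potassium 2-[2-(1,3-dioxolan-2-yl)-4,6-dimethoxyphenoxy]-4-methyl-6-[(3-methylbut-2-en-1-yl)oxy]benzoate (in situ) | Cc1cc(OCC=C(C)C)c(C(=O)[O-])c(Oc2c(C3OCCO3)cc(OC)cc2OC)c1.[K+] | intermediate
19 | 2-[2-(1,3-dioxolan-2-yl)-4,6-dimethoxyphenoxy]-4-methyl-6-[(3-methylbut-2-en-1-yl)oxy]benzoic acid | OC(=O)c1c(OCC=C(C)C)cc(C)cc1Oc1c(C2OCCO2)cc(OC)cc1OC | intermediate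
20 | methyl 2-[2-(1,3-dioxolan-2-yl)-4,6-dimethoxyphenoxy]-4-methyl-6-[(3-methylbut-2-en-1-yl)oxy]benzoate | COC(=O)c1c(OCC=C(C)C)cc(C)cc1Oc1c(C2OCCO2)cc(OC)cc1OC | intermediate
21 | methyl 2-(2-formyl-4,6-dimethoxyphenoxy)-4-methyl-6-[(3-methylbut-2-en-1-yl)oxy]benzoate (in situ) | COC(=O)c1c(OCC=C(C)C)cc(C)cc1Oc1c(C=O)cc(OC)cc1OC | intermediate
22 | methyl 2-[2-(hydroxymethyl)-4,6-dimethoxyphenoxy]-4-methyl-6-[(3-methylbut-2-en-1-yl)oxy]benzoate (CNP0573678.0) | COC(=O)c1c(OCC=C(C)C)cc(C)cc1Oc1c(CO)cc(OC)cc1OC | target

**Step count**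

Total: 9 steps. Longest linear sequence: 7 steps (steps 1, 2, 3, 4, 7, 8, 9); steps 5 and 6 form the second branch.

**Steps most likely to fail**

1. Step 7 (proposed new method). Three processes may undercut it:
   - The aryl anion may be protonated before it meets CO2, giving only the simple diaryl ether.
   - Under CO2 the phenoxide may be tied up reversibly as an aryl carbonate, which is less nucleophilic and can react through its carbonate oxygen followed by acyl transfer.
   - The aryne may be consumed intramolecularly by an ene reaction with the prenyl double bond.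

   The fallback uses known chemistry only. It sets out from aryllithium 6 and returns at aldehyde 21. Aryllithium 6, generated as in step 3, is quenched with methyl chloroformate instead of TMSCl to give methyl 2-{[N-(tert-butyldimethylsilyl)-N-isopropylcarbamoyl]oxy}-4-methyl-6-[(3-methylbut-2-en-1-yl)oxy]benzoate F1 (not isolated). Acidic work-up removes the N-silyl group to give methyl 2-[(isopropylcarbamoyl)oxy]-4-methyl-6-[(3-methylbut-2-en-1-yl)oxy]benzoate F2. Cleavage with Et2NH/DBU gives methyl 2-hydroxy-4-methyl-6-[(3-methylbut-2-en-1-yl)oxy]benzoate F3. The coupling partner 2-bromo-3,5-dimethoxybenzaldehyde F4 is made by NBS bromination of commercial 3,5-dimethoxybenzaldehyde. A copper-catalysed Ullmann diaryl ether synthesis (CuI, N,N-dimethylglycine, Cs2CO3, dioxane, 100 °C), in which the ortho-formyl group activates the bromide, should join F3 and F4 to aldehyde 21. Reduction with NaBH4 as in the second half of step 9 then gives 22.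

2. Step 3. Deprotonation at the allylic O–CH2 of the prenyl ether, followed by Wittig rearrangement or elimination, may compete with ring lithiation. Metalation at the carbon between the carbamate and the methyl group would erode regioselectivity.

   The fallback introduces silicon before the prenyl group. It sets out from orcinol 1 and returns at silylphenol 9. Orcinol is bis-carbamoylated (ClCONEt2, K2CO3, MeCN) to 5-methyl-1,3-phenylene bis(N,N-diethylcarbamate) F5. Lithiation with s-BuLi/TMEDA in THF at −78 °C gives the 2-lithio species F6, and TMSCl quench gives 5-methyl-2-(trimethylsilyl)-1,3-phenylene bis(N,N-diethylcarbamate) F7. Reductive cleavage of both carbamates with the Schwartz reagent, with near-neutral work-up, gives 5-methyl-2-(trimethylsilyl)benzene-1,3-diol F8. Mitsunobu mono-etherification with one equivalent of 3-methylbut-2-en-1-ol (PPh3, DIAD, THF, 0 °C), which avoids any base, gives 9. This is isolated and triflated with PhNTf2/DBU as in the second half of step 4 to give 10.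

3. Step 1. Over-alkylation to the bis-ether and C-prenylation of the electron-rich ring may lower the mono-ether selectivity.

   The fallback avoids a statistical alkylation. It sets out from prenyl bromide 2 and returns at 3. Commercial 3-bromo-5-methylphenol, which has a single hydroxyl group, is alkylated with 2 (K2CO3, acetone) to 1-bromo-3-methyl-5-[(3-methylbut-2-en-1-yl)oxy]benzene F9. Copper-catalysed hydroxylation of the aryl bromide (Cu(acac)2, oxalamide ligand, LiOH, DMSO/H2O, 80 °C) then gives 3; copper is chosen so that the allylic ether is not ionised.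

**Further compounds**

F1 | step 7 | methyl 2-{[N-(tert-butyldimethylsilyl)-N-isopropylcarbamoyl]oxy}-4-methyl-6-[(3-methylbut-2-en-1-yl)oxy]benzoate | COC(=O)c1c(OCC=C(C)C)cc(C)cc1OC(=O)N(C(C)C)[Si](C)(C)C(C)(C)C
F2 | step 7 | methyl 2-[(isopropylcarbamoyl)oxy]-4-methyl-6-[(3-methylbut-2-en-1-yl)oxy]benzoate | COC(=O)c1c(OCC=C(C)C)cc(C)cc1OC(=O)NC(C)C
F3 | step 7 | methyl 2-hydroxy-4-methyl-6-[(3-methylbut-2-en-1-yl)oxy]benzoate | COC(=O)c1c(O)cc(C)cc1OCC=C(C)C
F4 | step 7 | 2-bromo-3,5-dimethoxybenzaldehyde | COc1cc(OC)c(Br)c(C=O)c1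
F5 | step 3 | 5-methyl-1,3-phenylene bis(N,N-diethylcarbamate) | CCN(CC)C(=O)Oc1cc(C)cc(OC(=O)N(CC)CC)c1
F6 | step 3 | 2-lithio-5-methyl-1,3-phenylene bis(N,N-diethylcarbamate) | CCN(CC)C(=O)Oc1cc(C)cc(OC(=O)N(CC)CC)c1[Li]
F7 | step 3 | 5-methyl-2-(trimethylsilyl)-1,3-phenylene bis(N,N-diethylcarbamate) | CCN(CC)C(=O)Oc1cc(C)cc(OC(=O)N(CC)CC)c1[Si](C)(C)C
F8 | step 3 | 5-methyl-2-(trimethylsilyl)benzene-1,3-diol | Cc1cc(O)c([Si](C)(C)C)c(O)c1
F9 | step 1 | 1-bromo-3-methyl-5-[(3-methylbut-2-en-1-yl)oxy]benzene | Cc1cc(Br)cc(OCC=C(C)C)c1
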